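## Analysis of the target

Compound 22 (compound numbers as in the steps below) is a eudesmane. Ring A (C1–C2–C3–C4=C5–C10) and ring B (C5–C6–C7–C8–C9–C10) are fused at C5 and C10; C4 carries a methyl (C15), C10 the angular methyl (C14), and C7 the unit C11(=C13H2)–C12O2CH3. There are four stereocentres, C3 (S), C7 (R), C8 (R) and C10 (R). In the usual drawing the C3 acyloxy group, the C7 side chain, the C8 acetoxy group and the C10 methyl are all β. On the chair of ring B the C8 oxygen is therefore axial and syn to the C10 methyl, and the C7 chain is equatorial and cis to that oxygen, which is the arrangement of a ring-opened cis-fused 12,8-lactone. Sensitive groups are three different esters (an acrylate methyl ester, a hindered secondary acetate, an allylic (E)-3-methylpent-2-enoate with acidic γ-hydrogens), the C11=C13 Michael acceptor, the ionisable allylic C3–O bond next to the tetrasubstituted C4=C5 alkene, and the O8/C12 pair, which relactonises whenever O8 is free. The synthesis is hard because quaternary C10 cannot be corrected later and must direct C3, C7 and C8, because the acrylate survives neither hydride nor hydrogenation, and because three oxygens need three different acyl groups in a fixed order. The plan rests on ring B: the quaternary methyl carbon C10, an oxygen on C8 in a 1,3 relation to it and a carbon substituent on C7 are what a 2-silyloxy-3-alkylbuta-1,3-diene (C6–C7–C8–C9) leaves behind when it adds across the methyl-bearing alkene C5=C10 of a quinone. The quinone's two carbonyls (C1, C4) and its methoxy group (C3) then serve as the handles for ring A.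

## Retrosynthetic reasoning

22 ⇒ 21. The acetyl–O8 bond is cut first. A free 8β-hydroxyl beside the C12 ester tends to close back to the lactone, so the acetate is the last bond made and 21 is used at once.

21 ⇒ 19 (through 20). The methyl ester and the free O8 are traced back to the cis-fused 12,8-lactone of 19. The lactone protects O8 and C12 together, activates C11 for the one-carbon homologation, and records that O8 and the C7 chain are cis. Forward, hydroxide has to open the strained lactone faster than it touches the hindered enoate at O3, and carboxylate 20 has to be O-alkylated without passing through the free acid.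

19 ⇒ 17 + 18. The acyl–O3 bond is cut. Acid 18 is purchased and attached after all strongly basic steps, because its γ-hydrogens would not survive enolate chemistry, and before the lactone is opened, so that O3 and O8 never have to be told apart.

17 ⇒ 14. The C11=C13 bond is cut back to the unsubstituted lactone. The exocyclic acceptor is installed only after every hydride and hydrogenation step; the forward reaction is an aminomethylation of the lactone enolate followed by elimination.

14 ⇒ 13 ⇒ 11 (through 12). The C3–H and C8–H bonds come from two hydride additions steered by the C10 methyl. At C8 the axial approach is blocked, so the axial 8β-alcohol forms and lactonises onto the cis C7 chain. At C3 axial delivery to the enone gives the 3β-alcohol. Doing C8 first, while C3 is still an unreactive conjugated ketone, keeps the two events separate.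

11 ⇒ 10 ⇒ 8 (through 9). C1 and C2 of 11 come from hydrogenation of the disubstituted C1=C2 alkene of dienone 10. That dienone arises from 8 by moving the ring A oxygen from C1 to C3: reduction at C1 gives 9, and acid turns the allylic alcohol and enol ether into the C3 ketone. The same acid unmasks the C8 ketone and lets C7 settle with its chain equatorial.

8 ⇒ 7 ⇒ 6. The C4–C15 bond is cut. The C4 ketone of 6 can enolise only towards C5, so enol triflate 7 fixes C4=C5 unambiguously and a methyl cross-coupling installs C15. This avoids a tertiary carbinol whose dehydration could go towards C15.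

6 ⇒ 2 + 5. The C9–C10 and C5–C6 bonds are cut. This is the disconnection that carries the plan: ring B, the quaternary centre, the C8 oxygen as a silyl enol ether and the C7 carbon chain all come from one [4+2] reaction of quinone 2 with diene 5. The forward reaction has to choose the methylated alkene of 2, orient the silyloxy carbon 1,3 to C10, and set the face at C10 with a chelating chiral Lewis acid.

5 ⇒ 4 ⇒ 3 and 2 ⇒ 1. Diene 5 is the silyl enol ether of enone 4, which is keto ester 3 with one carbon added next to the ketone. Quinone 2 is the para-oxidation product of phenol 1. Both partners are one or two steps from purchased materials, so the risk sits in the cycloaddition.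

## Alternatives that were turned down

Alternative 1: Rings A and B are both opened by cutting C5–C10 and C3–C4, which leads to the acyclic dienyne keto ester A1. In A1 the but-2-ynyl group (C15–C4≡C5–C6) and a 1-silyloxydiene (C3=C2–C1=C10) are tied together through C6–C7–C8–C9. In the forward direction Ni(cod)2 (zerovalent nickel) with a triaryl phosphite would fold A1 by an intramolecular [4+2] reaction into the bicyclic dienone A2.
- For it: two rings, the tetrasubstituted C4=C5 alkene and two stereocentres (C3, C10) form in one neutral step. The C3 oxygen arrives at the right oxidation level, so no oxygen transposition and no C4 methylation are needed. On bonds per step and on redox economy in ring A this plan is stronger than the chosen one.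
- Against it: the cis relation of the C3 oxygen and the C10 methyl in A2 requires that the tether or the silyloxy group sit on an inside (Z) position of the diene. That geometry is hard to make selectively and slows the cyclisation.
- Against it: C3 and C10 would have to be induced from C7, an epimerisable centre α to a ketone, through a flexible tether, with no catalyst control.
- Against it: A1 is a long linear compound (stereocentre, skipped enyne, defined dienol ether), and after A2 the same late steps remain.
- Comparison: the chosen route offers catalyst control at C10 and partners made in one or two steps.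

Alternative 2: Only C1–C10 is cut, and ring B is taken from the chiral pool as the 5-isopropenyl-2-methylcyclohexenone A3, which carries the ring A chain on C5. In the forward direction KOt-Bu would remove the doubly activated C4 hydrogen; the extended enolate would add through C10 to the vinyl ketone and give the dione A4.
- For it: the C7 stereocentre and all fifteen carbons are present early, and no chiral catalyst is needed. The annulation makes C10, C4=C5 and the C3 carbonyl in one base-only step. On the source of chirality this plan is at least as strong as the chosen one.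
- Against it: A4 has its ring B oxygen at C9, whereas 22 needs oxygen at C8 and none at C9, so a 1,2-carbonyl transposition of several steps is unavoidable.
- Against it: the isopropenyl group must be oxidised at C12 up to the ester level in the presence of other alkenes.
- Against it: the face at C10 is decided only by a substituent in a 1,4 relation across ring B, a weak element of control.
- Comparison: the chosen route places O8 by the orientation of the cycloaddition and starts with C12 at the acid oxidation level.

Alternative 3: The C4=C5 alkene is cut by ring-closing metathesis, which leads to diene A5 (C5 exocyclic methylene, isopropenyl at C4, C10 set beforehand by a catalytic enantioselective alkylation). In the forward direction a second-generation Grubbs-type catalyst, RuCl2(=CHPh)(PCy3)(NHC) with N-o-tolyl groups on the carbene, would close ring A to the octalin A6.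
- For it: catalytic construction of C10 by enolate allylation is mature, so on the certainty of the absolute configuration at C10 this plan is stronger. The C3 oxygen is present without transposition, and the metathesis tolerates the functional groups.
- Against it: joining two 1,1-disubstituted alkenes into a tetrasubstituted one is the most demanding metathesis case.
- Against it: A6 has no carbon at C7, so the two-carbon chain must be introduced later by a regio- and stereoselective alkylation.
- Against it: C3 needs its own absolute-stereochemistry step, and the step count to A5 is high.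
- Comparison: the chosen route delivers ring B with the C7 carbon and the C8 oxygen in one step and spends its remaining steps on well-understood ring A adjustments.

Key step: step 4

Remark: the enantiomer of the binaphthol–titanium catalyst that gives (5S,10R)-6 is assigned by a test reaction.

## Route

Step 1
Reactants: 1 2-methoxy-5-methylphenol
Product: 2 2-methoxy-5-methyl-1,4-benzoquinone
Conditions: (KSO3)2NO (2.2 equiv), KH2PO4, H2O/acetone, 0 °C → rt
Reagents that add atoms: potassium nitrosodisulfonate, [K+].[K+].[O-]S(=O)(=O)N([O])S(=O)(=O)[O-]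
Why: Teuber oxidation: the phenoxyl radical is trapped para to oxygen by a second nitrosodisulfonate radical and loses imidodisulfonate. The only free position para to the hydroxyl of 1 is C4, so the 1,4-quinone should form.

Step 2
Reactants: 3 methyl 4-oxopentanoate (methyl levulinate)
Product: 4 methyl 3-methylidene-4-oxopentanoate
Conditions: (CH2O)n, i-Pr2NH2+ CF3CO2− (1 equiv), CF3CO2H (10 mol%), THF, reflux
Reagents that add atoms: formaldehyde (as paraformaldehyde), C=O
Why: Acid-mediated Mannich-type α-methylenation: the iminium ion is captured by the more substituted enol (C3, not the C5 methyl) and the β-amino ketone eliminates the amine in situ. The ester is a spectator.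

Step 3
Reactants: 4 methyl 3-methylidene-4-oxopentanoate
Product: 5 methyl 4-[(tert-butyldimethylsilyl)oxy]-3-methylidenepent-4-enoate
Conditions: TBSOTf (1.1 equiv), Et3N (1.5 equiv), CH2Cl2, 0 °C
Reagents that add atoms: tert-butyldimethylsilyl trifluoromethanesulfonate, CC(C)(C)[Si](C)(C)OS(=O)(=O)C(F)(F)F
Why: Soft enolisation: O-silylation of the enone carbonyl followed by loss of a methyl proton to the amine is the only path to a neutral enol ether. No strong base touches the allylic CH2 next to the ester, which a lithium amide could deprotonate.

Step 4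
Reactants: 2 2-methoxy-5-methyl-1,4-benzoquinone; 5 methyl 4-[(tert-butyldimethylsilyl)oxy]-3-methylidenepent-4-enoate
Product: 6 methyl 2-[(4aS,8aR)-7-[(tert-butyldimethylsilyl)oxy]-3-methoxy-8a-methyl-1,4-dioxo-1,4,4a,5,8,8a-hexahydronaphthalen-6-yl]acetate
Conditions: 1,1'-bi-2-naphthol (22 mol%, whichever enantiomer leads to (4aS,8aR)-6), TiCl2(O-i-Pr)2 (20 mol%), 4 Å MS (filtered off), CH2Cl2; then 2, 5 (1.5 equiv), −40 → −20 °C
Reagents that add atoms: none
Why: The tetravalent titanium centre is held in a five-membered chelate by the C4 carbonyl oxygen and the C3 methoxy oxygen of 2; this lowers the LUMO along O=C4–C5=C10 and makes the β-carbon C10 the electrophilic end, while the C2=C3 alkene, part of a donor-substituted vinylogous ester, stays out of the reaction (site selectivity). The reaction is a concerted, asynchronous normal-demand Diels–Alder addition in which the CH2 terminus next to the silyloxy carbon of 5 (C9, largest HOMO coefficient) bonds first to C10 and C6 then closes onto C5, so that C8–O ends up para to C5 (orientation). Two-point binding is chosen on purpose: a Lewis acid that binds through one oxygen only (a boron cation, for instance) could sit on the more basic C1 vinylogous-ester oxygen and reverse the orientation, whereas the chelate and the intrinsic polarisation of the quinone point the same way. Ring B is closed by this intermolecular [4+2] annulation, with both σ bonds formed suprafacially on diene and dienophile. C10 is set by the catalyst, whose binaphthyl group covers one face of the chelated C5=C10 alkene; C5 follows from the suprafacial addition (cis fusion) and is erased in step 5. Both diene termini are CH2 groups, so endo or exo approach creates no further isomers. The closest known reaction type is the binaphthol–titanium-catalysed Diels–Alder reaction of methyl- and methoxy-substituted benzoquinones with silyloxydienes.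

Step 5
Reactants: 6 methyl 2-[(4aS,8aR)-7-[(tert-butyldimethylsilyl)oxy]-3-methoxy-8a-methyl-1,4-dioxo-1,4,4a,5,8,8a-hexahydronaphthalen-6-yl]acetate
Product: 7 methyl 2-[(8aR)-7-[(tert-butyldimethylsilyl)oxy]-3-methoxy-8a-methyl-1-oxo-4-(trifluoromethanesulfonyloxy)-1,5,8,8a-tetrahydronaphthalen-6-yl]acetate
Conditions: KN(SiMe3)2 (1.05 equiv), THF, −78 °C; PhNTf2, −78 → 0 °C
Reagents that add atoms: N-phenylbis(trifluoromethanesulfonimide), O=S(=O)(N(c1ccccc1)S(=O)(=O)C(F)(F)F)C(F)(F)F
Why: Regioselective enolate formation and O-sulfonylation: C5–H is the only enolisable hydrogen next to either ring A carbonyl (C2 is vinylic, C10 quaternary) and is far more acidic than the ester α-CH2. One equivalent of base should therefore give the C4 enol triflate with C4=C5 in place; the C5 stereocentre is erased as planned.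

Step 6
Reactants: 7 methyl 2-[(8aR)-7-[(tert-butyldimethylsilyl)oxy]-3-methoxy-8a-methyl-1-oxo-4-(trifluoromethanesulfonyloxy)-1,5,8,8a-tetrahydronaphthalen-6-yl]acetate
Product: 8 methyl 2-[(8aR)-7-[(tert-butyldimethylsilyl)oxy]-3-methoxy-4,8a-dimethyl-1-oxo-1,5,8,8a-tetrahydronaphthalen-6-yl]acetate
Conditions: Me2Zn (1.5 equiv), Pd(PPh3)4 (5 mol%), THF, 0 → 40 °C
Reagents that add atoms: dimethylzinc, C[Zn]C
Why: Negishi cross-coupling of an enol triflate with a methylzinc reagent under zerovalent palladium. Dimethylzinc does not add to the vinylogous ester or the ester, and the transferred group has no β-hydrogen.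

Step 7
Reactants: 8 methyl 2-[(8aR)-7-[(tert-butyldimethylsilyl)oxy]-3-methoxy-4,8a-dimethyl-1-oxo-1,5,8,8a-tetrahydronaphthalen-6-yl]acetate
Product: 10 methyl (7R,10S)-3,8-dioxo-13-noreudesma-1,4-dien-12-oate, via allylic alcohol 9 (not isolated)
Conditions: NaBH4, CeCl3·7H2O, MeOH/THF, −20 → 0 °C; then 1 M aq. HCl, THF, 0 °C → rt
Reagents that add atoms: water, O
Why: Luche 1,2-reduction of the hindered vinylogous ester carbonyl (the ester is inert), then an acid-induced Stork–Danheiser-type transposition: the doubly allylic C1 hydroxyl ionises, water is captured at C3 and methanol is lost, giving the cross-conjugated dienone. The same acid hydrolyses the silyl enol ether to the C8 ketone and equilibrates C7 through the enol, so the CH2CO2CH3 group should take the equatorial β position; C7 is set under thermodynamic control.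

Step 8
Reactants: 10 methyl (7R,10S)-3,8-dioxo-13-noreudesma-1,4-dien-12-oate
Product: 11 methyl (7R,10R)-3,8-dioxo-13-noreudesm-4-en-12-oate
Conditions: H2 (1 atm), RhCl(PPh3)3 (10 mol%), benzene/EtOH, rt
Reagents that add atoms: none
Why: Homogeneous hydrogenation with RhCl(PPh3)3 reduces the cis-disubstituted C1=C2 alkene of a cross-conjugated dienone and leaves the tetrasubstituted C4=C5 alkene, both ketones and the ester untouched, as in the 1,2-dihydro derivatives of santonin-type dienones.

Step 9
Reactants: 11 methyl (7R,10R)-3,8-dioxo-13-noreudesm-4-en-12-oate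
Product: 13 (7R,8R,10R)-3-oxo-13-noreudesm-4-en-12,8-olide, via hydroxy ester 12 (not isolated)
Conditions: NaBH4 (1 equiv), MeOH/CH2Cl2 (1:1), −78 → −50 °C; aq. NH4Cl; crude in toluene, DBU (0.2 equiv), 40 °C
Reagents that add atoms: none
Why: Chemoselective borohydride reduction: at low temperature the saturated C8 ketone reacts much faster than the conjugated, tetrasubstituted enone. Hydride enters from the α face (equatorial attack) because the axial approach is blocked by the syn-axial C10 methyl, which should give the axial 8β-alcohol (C8 set by substrate control). This hydroxyl is cis to the C7 chain and closes the γ-lactone under amidine catalysis.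

Step 10
Reactants: 13 (7R,8R,10R)-3-oxo-13-noreudesm-4-en-12,8-olide
Product: 14 (3S,7R,8R,10R)-3-hydroxy-13-noreudesm-4-en-12,8-olide
Conditions: NaBH4, CeCl3·7H2O, MeOH, −40 → 0 °C
Reagents that add atoms: none
Why: Luche reduction gives 1,2-addition to the enone. Hydride adds axially from the α face, anti to the angular methyl, so the pseudo-equatorial 3β-alcohol should form (C3 set by substrate control), as with steroidal 4-en-3-ones; the lactone is not reduced.

Step 11
Reactants: 14 (3S,7R,8R,10R)-3-hydroxy-13-noreudesm-4-en-12,8-olide
Product: 17 (3S,7R,8R,10R)-3-hydroxyeudesma-4,11(13)-dien-12,8-olide, via Mannich base 15 (not isolated), via methiodide 16 (not isolated)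
Conditions: LiN(i-Pr)2 (2.3 equiv), THF, −78 °C; CH2=NMe2+ I− (3 equiv), −78 °C → rt; then MeI, MeOH, rt; then aq. NaHCO3, EtOAc, rt
Reagents that add atoms: N,N-dimethylmethyleneiminium iodide (Eschenmoser's salt), C=[N+](C)C.[I-]
Why: α-Methylenation of a γ-lactone through its enolate: Mannich reaction with a preformed iminium salt, N-methylation, then β-elimination of the ammonium group. The first equivalent of base turns the C3 hydroxyl into an inert lithium alkoxide and the second forms the enolate at C11; any O–CH2–NMe2 group formed at O3 falls apart on aqueous work-up.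

Step 12
Reactants: 17 (3S,7R,8R,10R)-3-hydroxyeudesma-4,11(13)-dien-12,8-olide; 18 (E)-3-methylpent-2-enoic acid
Product: 19 (3S,7R,8R,10R)-3-[(E)-3-methylpent-2-enoyloxy]eudesma-4,11(13)-dien-12,8-olide
Conditions: EDC·HCl (1.5 equiv), DMAP (0.2 equiv), CH2Cl2, 0 °C → rt
Reagents that add atoms: none
Why: Steglich esterification (carbodiimide activation, DMAP acyl transfer) of the equatorial allylic alcohol. The mild, weakly basic conditions should keep the (E)-enoate from deconjugating and leave the α-methylene lactone intact.

Step 13
Reactants: 19 (3S,7R,8R,10R)-3-[(E)-3-methylpent-2-enoyloxy]eudesma-4,11(13)-dien-12,8-olide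
Product: 21 methyl (3S,7R,8R,10R)-8-hydroxy-3-[(E)-3-methylpent-2-enoyloxy]eudesma-4,11(13)-dien-12-oate, via lithium carboxylate 20 (not isolated)
Conditions: LiOH·H2O (1.1 equiv), THF/H2O (3:1), 0 °C; concentrate; MeI (5 equiv), DMF, rt
Reagents that add atoms: lithium hydroxide, [Li+].[OH-]; iodomethane, CI
Why: Saponification of the strained α-methylene γ-lactone is much faster than that of the hindered β,β-disubstituted enoate at O3, so one equivalent of hydroxide should open only the lactone. The carboxylate is then O-alkylated without generating the free acid, which would relactonise.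

Step 14
Reactants: 21 methyl (3S,7R,8R,10R)-8-hydroxy-3-[(E)-3-methylpent-2-enoyloxy]eudesma-4,11(13)-dien-12-oate
Product: 22 methyl (3S,7R,8R,10R)-8-acetoxy-3-[(E)-3-methylpent-2-enoyloxy]eudesma-4,11(13)-dien-12-oate (CNP0118541.1)
Conditions: Ac2O (5 equiv), DMAP (0.3 equiv), Et3N, CH2Cl2, 0 °C → rt, on crude 21
Reagents that add atoms: acetic anhydride, CC(=O)OC(C)=O
Why: DMAP-catalysed acetylation of the axial 8β-hydroxyl; acyl transfer from the acetylpyridinium ion should outrun intramolecular transesterification to the lactone. No stereocentre is touched.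

## Compound list

1 | 2-methoxy-5-methylphenol | COc1ccc(C)cc1O | starting material
2 | 2-methoxy-5-methyl-1,4-benzoquinone | COC1=CC(=O)C(C)=CC1=O | intermediate
3 | methyl 4-oxopentanoate (methyl levulinate) | CC(=O)CCC(=O)OC | starting material
4 | methyl 3-methylidene-4-oxopentanoate | CC(=O)C(=C)CC(=O)OC | intermediate
5 | methyl 4-[(tert-butyldimethylsilyl)oxy]-3-methylidenepent-4-enoate | C=C(CC(=O)OC)C(=C)O[Si](C)(C)C(C)(C)C | intermediate
6 | methyl 2-[(4aS,8aR)-7-[(tert-butyldimethylsilyl)oxy]-3-methoxy-8a-methyl-1,4-dioxo-1,4,4a,5,8,8a-hexahydronaphthalen-6-yl]acetate (cis-fused; 5β-H, 10β-CH3 in eudesmane numbering) | COC1=CC(=O)[C@]2(C)CC(O[Si](C)(C)C(C)(C)C)=C(CC(=O)OC)C[C@@H]2C1=O | intermediate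
7 | methyl 2-[(8aR)-7-[(tert-butyldimethylsilyl)oxy]-3-methoxy-8a-methyl-1-oxo-4-(trifluoromethanesulfonyloxy)-1,5,8,8a-tetrahydronaphthalen-6-yl]acetate | COC1=CC(=O)[C@]2(C)CC(O[Si](C)(C)C(C)(C)C)=C(CC(=O)OC)CC2=C1OS(=O)(=O)C(F)(F)F | intermediate
8 | methyl 2-[(8aR)-7-[(tert-butyldimethylsilyl)oxy]-3-methoxy-4,8a-dimethyl-1-oxo-1,5,8,8a-tetrahydronaphthalen-6-yl]acetate | COC1=CC(=O)[C@]2(C)CC(O[Si](C)(C)C(C)(C)C)=C(CC(=O)OC)CC2=C1C | intermediate
9 | methyl 2-[(8aR)-7-[(tert-butyldimethylsilyl)oxy]-1-hydroxy-3-methoxy-4,8a-dimethyl-1,5,8,8a-tetrahydronaphthalen-6-yl]acetate (both C1 epimers) | COC1=CC(O)[C@]2(C)CC(O[Si](C)(C)C(C)(C)C)=C(CC(=O)OC)CC2=C1C | intermediate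
10 | methyl (7R,10S)-3,8-dioxo-13-noreudesma-1,4-dien-12-oate (7β-CH2CO2CH3, 10β-CH3) | COC(=O)C[C@H]1CC2=C(C)C(=O)C=C[C@]2(C)CC1=O | intermediate
11 | methyl (7R,10R)-3,8-dioxo-13-noreudesm-4-en-12-oate | COC(=O)C[C@H]1CC2=C(C)C(=O)CC[C@]2(C)CC1=O | intermediate
12 | methyl (7R,8R,10R)-8-hydroxy-3-oxo-13-noreudesm-4-en-12-oate (8β-OH) | COC(=O)C[C@H]1CC2=C(C)C(=O)CC[C@]2(C)C[C@H]1O | intermediate
13 | (7R,8R,10R)-3-oxo-13-noreudesm-4-en-12,8-olide (cis-fused lactone) | O=C1C[C@H]2CC3=C(C)C(=O)CC[C@]3(C)C[C@H]2O1 | intermediate
14 | (3S,7R,8R,10R)-3-hydroxy-13-noreudesm-4-en-12,8-olide (3β-OH) | O=C1C[C@H]2CC3=C(C)[C@@H](O)CC[C@]3(C)C[C@H]2O1 | intermediate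
15 | (3S,7R,8R,10R)-13-(dimethylamino)-3-hydroxyeudesm-4-en-12,8-olide (C11 epimers) | O=C1C(CN(C)C)[C@H]2CC3=C(C)[C@@H](O)CC[C@]3(C)C[C@H]2O1 | intermediate
16 | [(3S,7R,8R,10R)-3-hydroxy-12-oxoeudesm-4-en-12,8-olid-13-yl]trimethylammonium iodide (C11 epimers) | O=C1C(C[N+](C)(C)C)[C@H]2CC3=C(C)[C@@H](O)CC[C@]3(C)C[C@H]2O1.[I-] | intermediate
17 | (3S,7R,8R,10R)-3-hydroxyeudesma-4,11(13)-dien-12,8-olide | O=C1C(=C)[C@H]2CC3=C(C)[C@@H](O)CC[C@]3(C)C[C@H]2O1 | intermediate
18 | (E)-3-methylpent-2-enoic acid | CC/C(C)=C/C(=O)O | starting material
19 | (3S,7R,8R,10R)-3-[(E)-3-methylpent-2-enoyloxy]eudesma-4,11(13)-dien-12,8-olide | O=C1C(=C)[C@H]2CC3=C(C)[C@@H](OC(=O)/C=C(\C)CC)CC[C@]3(C)C[C@H]2O1 | intermediate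
20 | lithium (3S,7R,8R,10R)-8-hydroxy-3-[(E)-3-methylpent-2-enoyloxy]eudesma-4,11(13)-dien-12-oate | C=C(C(=O)[O-])[C@H]1CC2=C(C)[C@@H](OC(=O)/C=C(\C)CC)CC[C@]2(C)C[C@H]1O.[Li+] | intermediate
21 | methyl (3S,7R,8R,10R)-8-hydroxy-3-[(E)-3-methylpent-2-enoyloxy]eudesma-4,11(13)-dien-12-oate | C=C(C(=O)OC)[C@H]1CC2=C(C)[C@@H](OC(=O)/C=C(\C)CC)CC[C@]2(C)C[C@H]1O | intermediate
22 | methyl (3S,7R,8R,10R)-8-acetoxy-3-[(E)-3-methylpent-2-enoyloxy]eudesma-4,11(13)-dien-12-oate (CNP0118541.1) | C=C(C(=O)OC)[C@H]1CC2=C(C)[C@@H](OC(=O)/C=C(\C)CC)CC[C@]2(C)C[C@H]1OC(C)=O | target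

## Step count and least certain steps

Total: 14 steps. Longest linear sequence: 13 steps (3 → 22, steps 2 to 14).

Step 4 (key step). Most likely to go wrong is incomplete discrimination of the two faces of the C5=C10 alkene: the alkene is trisubstituted, the transition state is early and asynchronous, and the first bond forms at the fully substituted carbon, away from the ligand. A second concern is Lewis-acid-induced loss of the silyl group from 5 before ring closure. Fallback: starting from 2 and 5, the cycloaddition is run with SnCl4 (1 equiv, CH2Cl2, −78 °C), which chelates in the same way and should give the same orientation as a racemate. The enantiomers are then separated by preparative chromatography on a chiral stationary phase; the mirror-image adduct F1 is set aside, and 6 rejoins the route at step 5.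

Step 7. Most likely to go wrong is premature methanolysis of the silyl enol ether in the cerium-containing methanol; the liberated C8 ketone would then be reduced before C7 has equilibrated. Slow reduction of the hindered vinylogous ester makes this worse. Fallback: starting from 8, the enol ether is cleaved on purpose (HF·pyridine, THF, 0 °C; then catalytic DBU) to the equilibrated diketone F5. NaBH4/CeCl3·7H2O then reduces both the C8 and C1 carbonyls to the diol F6. 1 M HCl in THF effects the transposition and lactonisation to the dienone lactone F7, and hydrogenation over RhCl(PPh3)3 gives 13, where the route is rejoined.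

Step 11. Most likely to go wrong is incomplete C-aminomethylation: the alkoxide–enolate dianion may aggregate, and the alkoxide may consume the iminium salt. Fallback: starting from 14, the hydroxyl is silylated (TBSCl, imidazole, DMF) to the silyl ether F8. Methylenation as in step 11, with 1.2 equiv of LiN(i-Pr)2, passes through the Mannich base F9 and the methiodide F10 to the silylated methylene lactone F11. HF·pyridine in THF then gives 17, where the route is rejoined.

Step 13. Most likely to go wrong is partial hydrolysis of the O3 enoate, or conjugate addition of hydroxide at C13, competing with lactone opening. Fallback: the order is changed. Starting from 17, LiOH and then MeI in DMF give, through the lithium carboxylate F12, the diol methyl ester F13. Its equatorial allylic 3β-hydroxyl is then acylated with 18 (EDC·HCl, DMAP, 1.0 equiv, −20 °C) in preference to the axial 8β-hydroxyl, which is syn to the C10 methyl. This gives 21, where the route is rejoined.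

Step 2. Most likely to go wrong is partial aminomethylation at the C5 methyl and oligomerisation of the reactive enone on concentration. Fallback: a regiodefined synthesis starting from purchased 4-methyl hydrogen itaconate F2. Oxalyl chloride with catalytic DMF gives the acid chloride F3, and palladium-catalysed acylation of Me2Zn (Pd(PPh3)4, THF, 0 °C) gives 4, where the route is rejoined.

Step 5. Most likely to go wrong is decomposition of the cross-conjugated enolate or of triflate 7 before the coupling, since 7 is an electron-poor dienyl triflate. Fallback: starting from 6, MeTi(O-i-Pr)3 (THF, −40 °C → rt) adds to the C4 ketone only, giving the tertiary carbinol F4. Dehydration into conjugation with Burgess reagent (or SOCl2/pyridine if the hydroxyl and C5–H are anti) gives 8, where the route is rejoined.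

## Further compounds

F1 | step 4 | mirror-image adduct, methyl 2-[(4aR,8aS)-7-[(tert-butyldimethylsilyl)oxy]-3-methoxy-8a-methyl-1,4-dioxo-1,4,4a,5,8,8a-hexahydronaphthalen-6-yl]acetate | COC1=CC(=O)[C@@]2(C)CC(O[Si](C)(C)C(C)(C)C)=C(CC(=O)OC)C[C@H]2C1=O
F2 | step 2 | 4-methyl hydrogen itaconate (4-methoxy-2-methylidene-4-oxobutanoic acid) | C=C(CC(=O)OC)C(=O)O
F3 | step 2 | methyl 3-(chlorocarbonyl)but-3-enoate | C=C(CC(=O)OC)C(=O)Cl
F4 | step 5 | methyl 2-[(4aS,8aR)-7-[(tert-butyldimethylsilyl)oxy]-4-hydroxy-3-methoxy-4,8a-dimethyl-1-oxo-1,4,4a,5,8,8a-hexahydronaphthalen-6-yl]acetate (C4 epimers) | COC1=CC(=O)[C@]2(C)CC(O[Si](C)(C)C(C)(C)C)=C(CC(=O)OC)C[C@@H]2C1(C)O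
F5 | step 7 | methyl (7R,10R)-3-methoxy-1,8-dioxo-13-noreudesma-2,4-dien-12-oate | COC1=CC(=O)[C@]2(C)CC(=O)[C@@H](CC(=O)OC)CC2=C1C
F6 | step 7 | methyl (7R,8R,10R)-1,8-dihydroxy-3-methoxy-13-noreudesma-2,4-dien-12-oate (C1 epimers) | COC1=CC(O)[C@]2(C)C[C@@H](O)[C@@H](CC(=O)OC)CC2=C1C
F7 | step 7 | (7R,8R,10S)-3-oxo-13-noreudesma-1,4-dien-12,8-olide | O=C1C[C@H]2CC3=C(C)C(=O)C=C[C@]3(C)C[C@H]2O1
F8 | step 11 | (3S,7R,8R,10R)-3-[(tert-butyldimethylsilyl)oxy]-13-noreudesm-4-en-12,8-olide | O=C1C[C@H]2CC3=C(C)[C@@H](O[Si](C)(C)C(C)(C)C)CC[C@]3(C)C[C@H]2O1
F9 | step 11 | (3S,7R,8R,10R)-3-[(tert-butyldimethylsilyl)oxy]-13-(dimethylamino)eudesm-4-en-12,8-olide (C11 epimers) | O=C1C(CN(C)C)[C@H]2CC3=C(C)[C@@H](O[Si](C)(C)C(C)(C)C)CC[C@]3(C)C[C@H]2O1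
F10 | step 11 | methiodide of F9 (C11 epimers) | O=C1C(C[N+](C)(C)C)[C@H]2CC3=C(C)[C@@H](O[Si](C)(C)C(C)(C)C)CC[C@]3(C)C[C@H]2O1.[I-]
F11 | step 11 | (3S,7R,8R,10R)-3-[(tert-butyldimethylsilyl)oxy]eudesma-4,11(13)-dien-12,8-olide | O=C1C(=C)[C@H]2CC3=C(C)[C@@H](O[Si](C)(C)C(C)(C)C)CC[C@]3(C)C[C@H]2O1
F12 | step 13 | lithium (3S,7R,8R,10R)-3,8-dihydroxyeudesma-4,11(13)-dien-12-oate | C=C(C(=O)[O-])[C@H]1CC2=C(C)[C@@H](O)CC[C@]2(C)C[C@H]1O.[Li+]
F13 | step 13 | methyl (3S,7R,8R,10R)-3,8-dihydroxyeudesma-4,11(13)-dien-12-oate | C=C(C(=O)OC)[C@H]1CC2=C(C)[C@@H](O)CC[C@]2(C)C[C@H]1O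
A1 | alternative 1 | tert-butyl (3R,6Z,8E)-3-(but-2-yn-1-yl)-9-[(tert-butyldimethylsilyl)oxy]-6-methyl-4-oxonona-6,8-dienoate | CC#CC[C@H](CC(=O)OC(C)(C)C)C(=O)C/C(C)=C\C=C\O[Si](C)(C)C(C)(C)C
A2 | alternative 1 | tert-butyl (3S,7R,10S)-3-[(tert-butyldimethylsilyl)oxy]-8-oxo-13-noreudesma-1,4-dien-12-oate | CC(C)(C)OC(=O)C[C@H]1CC2=C(C)[C@@H](O[Si](C)(C)C(C)(C)C)C=C[C@]2(C)CC1=O
A3 | alternative 2 | (5S)-2-methyl-3-(3-oxopent-4-en-2-yl)-5-(prop-1-en-2-yl)cyclohex-2-en-1-one (side-chain epimers) | C=CC(=O)C(C)C1=C(C)C(=O)C[C@@H](C(C)=C)C1
A4 | alternative 2 | (7S,10S)-eudesma-4,11-diene-3,9-dione | C=C(C)[C@H]1CC2=C(C)C(=O)CC[C@]2(C)C(=O)C1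
A5 | alternative 3 | (7R)-7-[(3S)-3-[(tert-butyldimethylsilyl)oxy]-4-methylpent-4-en-1-yl]-7-methyl-8-methylidene-1,4-dioxaspiro[4.5]decane | C=C1CCC2(OCCO2)C[C@@]1(C)CC[C@H](O[Si](C)(C)C(C)(C)C)C(C)=C
A6 | alternative 3 | (3S,10R)-3-[(tert-butyldimethylsilyl)oxy]-8,8-(ethylenedioxy)-11,12,13-trinoreudesm-4-ene | C1CC2=C(C)[C@@H](O[Si](C)(C)C(C)(C)C)CC[C@]2(C)CC13OCCO3
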